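**Assumptions (one line each)**
- (2S)-Naringenin is bought enantiopure (commercial, made by enzymatic hydrolysis of grapefruit naringin), so C2 is never formed in this route.
- In the 5-OH···O=C4 chelated tautomer the A-ring double bond is localized at C6=C7, so the 7-O-geranyl group should deliver the chain to C6 rather than C8.

**Retrosynthetic overview**
- Bonannione A is 6-geranyl-(2S)-naringenin. The C6–CH2 bond of the geranyl chain comes from a photochemical [1,3] O→C shift of the 7-O-geranyl ether. A thermal [3,3] Claisen would give the branched, quaternary α,α-dimethylallyl isomer instead.
- The 7-O-geranyl ether comes from selective alkylation of the most acidic phenol (7-OH) of (S)-naringenin with geranyl bromide.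
- No ring is formed. Both rings and the C2 stereocentre are already present in (S)-naringenin.

---

**Step 1**
Reactants: **1** (2S)-naringenin; **2** geranyl bromide ((2E)-1-bromo-3,7-dimethylocta-2,6-diene)
Product: **3** 7-O-geranyl-(2S)-naringenin
Conditions: K2CO3 (1.1 equiv), acetone, 25 °C, 12 h
Reagents that add atoms: geranyl bromide, CC(C)=CCC/C(C)=C/CBr
Why: The 7-OH (pKa ≈ 7) is far more acidic than the 4'-OH, and the 5-OH is locked in a chelate with C4=O, so one equivalent of mild base gives selective 7-O SN2 Williamson alkylation with retention of the E-alkene. The C2 centre is not touched, and the mild carbonate at room temperature avoids flavanone ring-opening and racemization.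

**Step 2**
Reactants: **3** 7-O-geranyl-(2S)-naringenin
Product: **4** bonannione A, 6-geranyl-(2S)-naringenin
Conditions: hν (310 nm), degassed MeCN (5 mM), flow photoreactor (FEP tubing), 25 °C, about 2–3 h residence time
Reagents that add atoms: none (isomerization)
Why: Proposed new method: excitation of the 5-hydroxy-chromanone chromophore, with excited-state proton transfer reinforcing the C6=C7 localization, homolyses the O7–CH2 bond to give a caged 7-phenoxyl/geranyl radical pair. The primary terminus of the allyl radical recombines at the adjacent C6, and the resulting cyclohexadienone tautomerizes to the 7-OH phenol. This is the photo-Claisen ([1,3] O→C) rearrangement of aryl allyl ethers, extended to a polyphenolic chiral flavanone. It keeps the linear E-geranyl chain that a thermal [3,3] shift would convert to the branched isomer. The C2 centre is remote from the radical pair and is not involved, so its (S) configuration is retained.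

---

**Compound list**

| No. | Name | SMILES | Role |
|---|---|---|---|
| 1 | (2S)-naringenin | Oc1cc2c(c(O)c1)C(=O)C[C@@H](c1ccc(O)cc1)O2 | starting material |
| 2 | geranyl bromide | CC(C)=CCC/C(C)=C/CBr | starting material |
| 3 | 7-O-geranyl-(2S)-naringenin | CC(C)=CCC/C(C)=C/COc1cc2c(c(O)c1)C(=O)C[C@@H](c1ccc(O)cc1)O2 | intermediate |
| 4 | bonannione A, 6-geranyl-(2S)-naringenin | CC(C)=CCC/C(C)=C/Cc1c(O)cc2c(c1O)C(=O)C[C@@H](c1ccc(O)cc1)O2 | target |

**Total step count:** 2
**Longest linear sequence:** 2 steps, from (2S)-naringenin

**Three most likely failure points**
The route has only two steps, so the third item is a second failure mode inside Step 2.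

1. **Step 2, regiochemistry and chain integrity (the proposed new step).** Risks are C8 versus C6 recombination, branched (tertiary) or Z-geranyl products, and cage escape leading to 7-OH cleavage.
   - Fallback (known chemistry): skip the O-ether and C-geranylate (2S)-naringenin directly with geranyl bromide under aqueous KOH/MeOH or K2CO3/DMF at 0 °C. Separate the 6- and 8-geranyl regioisomers by preparative HPLC and check ee.
2. **Step 1, selectivity.** Over-alkylation at 4'-O (giving the 7,4'-diether) or C-alkylation, and base-induced racemization.
   - Fallback: a Mitsunobu etherification of the 7-OH with geraniol (PPh3, DIAD, THF, 0 °C), which is selective for the most acidic phenol and needs no carbonate base.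
3. **Step 2, stereochemical erosion.** Photochemical C2–O1 cleavage or ring-opening to the 2'-hydroxychalcone, followed by non-selective reclosure.
   - Fallback: avoid irradiating the flavanone altogether. Use the known sequence of geranylating 2,4,6-trihydroxyacetophenone, Claisen–Schmidt condensation with 4-hydroxybenzaldehyde, and cyclization to racemic flavanone. Then resolve by preparative chiral HPLC to isolate the (S)-enantiomer.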